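**Plan**

1. Retrosynthesis (halimane numbering, C18 = carboxyl carbon on C4): the methyl ester and the acetate are rejoined as one ester C18(=O)–O–C15, an 11-membered lactone that is not in the target. Ring A is then cut at C4–C5 and C2–C3 (retro-Diels–Alder) to a methacrylate held on O-15 of a 1-vinylcyclohexene (ring B).
2. Enabling feature: ring A is a cyclohexene (C1=C10) whose homoallylic C4 carries CO2R and CH3, i.e. the adduct of the diene C2=C1–C10=C5 with a methacrylate C3=C4. The C4 carboxyl and the C9 side chain are cis on the octalin and end in C18=O and O–C15, so a single ester bond can tie dienophile to diene.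
3. Further cuts: C14–C15 and C13–CH3 (alkyne carboalumination/formaldehyde), C10–C1 (enol triflate vinylation), C9–C11 (enolate alkylation), C8–CH3 (conjugate addition).
4. Forward: ring B is bought as 2-methylcyclohex-2-enone; the side chain and the vinyl group are attached; ring A closes last in a Lewis-acid-promoted type 2 intramolecular Diels–Alder reaction; methanolysis and acetylation open the tether into the two ester groups of the target.
5. Stereochemistry: C8 from catalyst-controlled conjugate addition; C9 from alkylation anti to the C8 methyl; C5 and C4 from C9 through the tether (diene face and endo orientation); 13E from syn carbometalation.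

Key step: step 9

Remark: ring A = C1–C5 and C10, ring B = C5–C10, side chain C11–C16, C17 on C8, C20 on C9, C19 = methyl on C4; in this numbering the target is (4S,5R,8R,9S,13E).

**Route**

Step 1
Reactants: 1 2-methylcyclohex-2-en-1-one
Product: 3 trimethyl{[(3R)-2,3-dimethylcyclohex-1-en-1-yl]oxy}silane, via dimethylaluminium enolate 2 (not isolated)
Conditions: Me3Al, CuTC (2 mol %), chiral phosphoramidite ligand (4 mol %, the enantiomer that gives the 3R adduct), Et2O, −30 °C; then TMSOTf, THF, −30 → 0 °C
Reagents that add atoms: trimethylaluminium, C[Al](C)C; trimethylsilyl trifluoromethanesulfonate, C[Si](C)(C)OS(=O)(=O)C(F)(F)F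
Why: Copper-catalysed asymmetric conjugate addition of Me3Al to an α-substituted cyclic enone, in which the chiral Cu–phosphoramidite complex selects the enone face and so sets C8 (3R), followed by O-silylation of the aluminium enolate to store the regiodefined tetrasubstituted enolate.

Step 2
Reactants: 4 4-(trimethylsilyl)but-3-yn-1-ol
Product: 5 4-(trimethylsilyl)but-3-yn-1-yl trifluoromethanesulfonate
Conditions: Tf2O, 2,6-lutidine, CH2Cl2, −78 → −30 °C; filtered through silica and used at once
Reagents that add atoms: trifluoromethanesulfonic anhydride, O=S(=O)(OS(=O)(=O)C(F)(F)F)C(F)(F)F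
Why: O-Sulfonylation of a primary alcohol gives a primary alkyl triflate, an electrophile reactive enough for a hindered enolate, with the alkyne masked as its silane.

Step 3
Reactants: 3 trimethyl{[(3R)-2,3-dimethylcyclohex-1-en-1-yl]oxy}silane; 5 4-(trimethylsilyl)but-3-yn-1-yl trifluoromethanesulfonate
Product: 7 (2S,3R)-2,3-dimethyl-2-[4-(trimethylsilyl)but-3-yn-1-yl]cyclohexan-1-one, via lithium enolate 6 (not isolated)
Conditions: MeLi, THF, 0 °C → rt; then 5, −78 → −20 °C
Reagents that add atoms: methyllithium, [Li]C (supplies only the lithium of 6; no atom of it remains in 7)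
Why: Cleavage of the silyl enol ether by MeLi gives the regiodefined lithium enolate, and its C-alkylation (enolate alkylation) by the primary triflate should occur anti to the pseudoaxial C8 methyl group, setting the quaternary C9 (2S) with the two methyl groups cis.

Step 4
Reactants: 7 (2S,3R)-2,3-dimethyl-2-[4-(trimethylsilyl)but-3-yn-1-yl]cyclohexan-1-one
Product: 9 (5R,6S)-5,6-dimethyl-6-[4-(trimethylsilyl)but-3-yn-1-yl]cyclohex-1-en-1-yl trifluoromethanesulfonate, via potassium enolate 8 (not isolated)
Conditions: KHMDS, THF, −78 °C; then PhNTf2, −78 → 0 °C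
Reagents that add atoms: N-phenylbis(trifluoromethanesulfonimide), O=S(=O)(N(c1ccccc1)S(=O)(=O)C(F)(F)F)C(F)(F)F; potassium hexamethyldisilazide, C[Si](C)(C)[N-][Si](C)(C)C.[K+] (supplies only the potassium of 8)
Why: Enol triflate formation is regiospecific because the other α-carbon (C9) is quaternary, so enolization can only place the double bond at C10=C5.

Step 5
Reactants: 9 (5R,6S)-5,6-dimethyl-6-[4-(trimethylsilyl)but-3-yn-1-yl]cyclohex-1-en-1-yl trifluoromethanesulfonate
Product: 10 trimethyl{4-[(1S,6R)-2-ethenyl-1,6-dimethylcyclohex-2-en-1-yl]but-1-yn-1-yl}silane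
Conditions: tributyl(vinyl)stannane, Pd(PPh3)4 (5 mol %), LiCl, THF, reflux
Reagents that add atoms: tributyl(vinyl)stannane, C=C[Sn](CCCC)(CCCC)CCCC
Why: Stille cross-coupling of an enol triflate with a vinylstannane installs C1–C2 and gives the 1-vinylcyclohexene diene; the silylated alkyne cannot enter alkynyl coupling.

Step 6
Reactants: 10 trimethyl{4-[(1S,6R)-2-ethenyl-1,6-dimethylcyclohex-2-en-1-yl]but-1-yn-1-yl}silane
Product: 11 (5R,6S)-6-(but-3-yn-1-yl)-1-ethenyl-5,6-dimethylcyclohex-1-ene
Conditions: K2CO3 (cat.), MeOH, rt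
Reagents that add atoms: none
Why: Methoxide-mediated protodesilylation of an alkynylsilane frees the terminal alkyne and leaves the diene untouched.

Step 7
Reactants: 11 (5R,6S)-6-(but-3-yn-1-yl)-1-ethenyl-5,6-dimethylcyclohex-1-ene
Product: 14 (2E)-5-[(1S,6R)-2-ethenyl-1,6-dimethylcyclohex-2-en-1-yl]-3-methylpent-2-en-1-ol, via alkenyldimethylalane 12 (not isolated), via lithium alkenylaluminate 13 (not isolated)
Conditions: Me3Al, Cp2ZrCl2 (0.3 equiv), CH2Cl2, 0 °C → rt; volatiles removed; n-BuLi, hexane/THF, −78 °C; (CH2O)n, −78 °C → rt; aq. Rochelle salt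
Reagents that add atoms: trimethylaluminium, C[Al](C)C; formaldehyde (as paraformaldehyde), C=O; n-butyllithium, [Li]CCCC (its butyl group and lithium are in 13 only, not in 14)
Why: Negishi zirconium-catalysed carboalumination adds CH3 and Al syn across the terminal alkyne (methyl to the internal carbon), a reaction selective for alkynes over alkenes and dienes, and the derived ate complex hydroxymethylates with retention, so the 13E trisubstituted allylic alcohol should form as a single geometric isomer.

Step 8
Reactants: 14 (2E)-5-[(1S,6R)-2-ethenyl-1,6-dimethylcyclohex-2-en-1-yl]-3-methylpent-2-en-1-ol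
Product: 15 (2E)-5-[(1S,6R)-2-ethenyl-1,6-dimethylcyclohex-2-en-1-yl]-3-methylpent-2-en-1-yl 2-methylprop-2-enoate
Conditions: methacryloyl chloride, Et3N, DMAP (cat.), BHT (trace), CH2Cl2, 0 °C
Reagents that add atoms: methacryloyl chloride, C=C(C)C(=O)Cl
Why: Acylation of the primary allylic alcohol attaches the dienophile (C3, C4, C18, C19) to O-15 through the ester bond that serves as the tether.

Step 9
Reactants: 15 (2E)-5-[(1S,6R)-2-ethenyl-1,6-dimethylcyclohex-2-en-1-yl]-3-methylpent-2-en-1-yl 2-methylprop-2-enoate
Product: 16 (4S,5R,8R,9S)-halima-1(10),13E-dien-18,15-olide (octalin with an 11-membered lactone running from the C4 carbonyl over O-15 and the side chain to C9)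
Conditions: Me2AlCl (2 equiv), CH2Cl2, slow addition of 15 to 2 mM final concentration, −20 °C → rt
Reagents that add atoms: none
Why: Me2AlCl binds the ester carbonyl of the tethered methacrylate and lowers its LUMO, and the s-cis 1-vinylcyclohexene (C5=C10–C1=C2) adds to C3=C4 in a concerted, asynchronous [4+2] cycloaddition in which the unhindered C2–C3 bond leads. The closest known reaction type is the Lewis-acid-promoted type 2 intramolecular Diels–Alder reaction of ester-tethered trienes (tether on the internal diene carbon, here through C9), run as a macrocyclizing cycloaddition under high dilution. Ring A closes as the six-membered [4π+2π] ring through the C4–C5 and C2–C3 bonds, leaving the double bond at C1=C10, while the 11-membered lactone closes at the same time as the 1,3-bridged ("meta") ring that type 2 tethers favour and is not part of the target. C5 is controlled by C9: the tether leaves from the C11 methylene, so the dienophile is delivered to the diene face that carries C11, which is also the face opposite the pseudoaxial C9 methyl group, and H-5 should end up anti to the side chain. C4 is controlled by the tether too: the carbonyl carbon has to point back over C10 towards C9 (ester endo, methyl exo), which places C18 cis to the C9 side chain and the C4 methyl on the other face. The step needs "ortho" regiochemistry (C4 to C5, not to C2), secured by the tether and by the pairing of the acrylate β-carbon C3 with the unsubstituted diene terminus C2, and it needs ring closure to outrun oligomerization, which the dilution secures.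

Step 10
Reactants: 16 (4S,5R,8R,9S)-halima-1(10),13E-dien-18,15-olide
Product: 17 methyl (1S,5S,6R,8aR)-5-[(3E)-5-hydroxy-3-methylpent-3-en-1-yl]-1,5,6-trimethyl-1,2,3,5,6,7,8,8a-octahydronaphthalene-1-carboxylate
Conditions: NaOMe (0.3 equiv), MeOH, 60 °C
Reagents that add atoms: methanol, CO
Why: Transesterification (methanolysis) of the strained bridged lactone in methanol as solvent should open the tether to the methyl ester and the free C15 alcohol; no stereocentre is epimerizable because C4 is quaternary.

Step 11
Reactants: 17 methyl (1S,5S,6R,8aR)-5-[(3E)-5-hydroxy-3-methylpent-3-en-1-yl]-1,5,6-trimethyl-1,2,3,5,6,7,8,8a-octahydronaphthalene-1-carboxylate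
Product: 18 methyl (1S,5S,6R,8aR)-5-[(3E)-5-acetoxy-3-methylpent-3-en-1-yl]-1,5,6-trimethyl-1,2,3,5,6,7,8,8a-octahydronaphthalene-1-carboxylate (CNP0209995.1)
Conditions: Ac2O, pyridine, DMAP (cat.), CH2Cl2, 0 °C → rt
Reagents that add atoms: acetic anhydride, CC(=O)OC(C)=O
Why: Acetylation of the primary allylic alcohol completes the target without touching the hindered methyl ester or the alkenes.

**Compound list**

1 | 2-methylcyclohex-2-en-1-one | CC1=CCCCC1=O | starting material
2 | dimethylaluminium (3R)-2,3-dimethylcyclohex-1-en-1-olate (formed in the flask) | C[C@@H]1CCCC(O[Al](C)C)=C1C | intermediate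
3 | trimethyl{[(3R)-2,3-dimethylcyclohex-1-en-1-yl]oxy}silane | C[C@@H]1CCCC(O[Si](C)(C)C)=C1C | intermediate
4 | 4-(trimethylsilyl)but-3-yn-1-ol | C[Si](C)(C)C#CCCO | starting material
5 | 4-(trimethylsilyl)but-3-yn-1-yl trifluoromethanesulfonate | C[Si](C)(C)C#CCCOS(=O)(=O)C(F)(F)F | intermediate
6 | lithium (3R)-2,3-dimethylcyclohex-1-en-1-olate (formed in the flask) | C[C@@H]1CCCC([O-])=C1C.[Li+] | intermediate
7 | (2S,3R)-2,3-dimethyl-2-[4-(trimethylsilyl)but-3-yn-1-yl]cyclohexan-1-one | O=C1CCC[C@@H](C)[C@]1(C)CCC#C[Si](C)(C)C | intermediate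
8 | potassium (5R,6S)-5,6-dimethyl-6-[4-(trimethylsilyl)but-3-yn-1-yl]cyclohex-1-en-1-olate (formed in the flask) | [K+].[O-]C1=CCC[C@@H](C)[C@]1(C)CCC#C[Si](C)(C)C | intermediate
9 | (5R,6S)-5,6-dimethyl-6-[4-(trimethylsilyl)but-3-yn-1-yl]cyclohex-1-en-1-yl trifluoromethanesulfonate | FC(F)(F)S(=O)(=O)OC1=CCC[C@@H](C)[C@]1(C)CCC#C[Si](C)(C)C | intermediate
10 | trimethyl{4-[(1S,6R)-2-ethenyl-1,6-dimethylcyclohex-2-en-1-yl]but-1-yn-1-yl}silane | C=CC1=CCC[C@@H](C)[C@]1(C)CCC#C[Si](C)(C)C | intermediate
11 | (5R,6S)-6-(but-3-yn-1-yl)-1-ethenyl-5,6-dimethylcyclohex-1-ene | C=CC1=CCC[C@@H](C)[C@]1(C)CCC#C | intermediate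
12 | [(1E)-4-[(1S,6R)-2-ethenyl-1,6-dimethylcyclohex-2-en-1-yl]-2-methylbut-1-en-1-yl]dimethylalane (formed in the flask) | C=CC1=CCC[C@@H](C)[C@]1(C)CC/C(C)=C/[Al](C)C | intermediate
13 | lithium butyl[(1E)-4-[(1S,6R)-2-ethenyl-1,6-dimethylcyclohex-2-en-1-yl]-2-methylbut-1-en-1-yl]dimethylaluminate (formed in the flask) | [Li+].C=CC1=CCC[C@@H](C)[C@]1(C)CC/C(C)=C/[Al-](C)(C)CCCC | intermediate
14 | (2E)-5-[(1S,6R)-2-ethenyl-1,6-dimethylcyclohex-2-en-1-yl]-3-methylpent-2-en-1-ol | C=CC1=CCC[C@@H](C)[C@]1(C)CC/C(C)=C/CO | intermediate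
15 | (2E)-5-[(1S,6R)-2-ethenyl-1,6-dimethylcyclohex-2-en-1-yl]-3-methylpent-2-en-1-yl 2-methylprop-2-enoate | C=CC1=CCC[C@@H](C)[C@]1(C)CC/C(C)=C/COC(=O)C(C)=C | intermediate
16 | (4S,5R,8R,9S)-halima-1(10),13E-dien-18,15-olide (11-membered lactone bridging C4 and C9) | O=C3[C@@]1(C)CCC=C2[C@H]1CC[C@@H](C)[C@]2(C)CC/C(C)=C/CO3 | intermediate
17 | methyl (1S,5S,6R,8aR)-5-[(3E)-5-hydroxy-3-methylpent-3-en-1-yl]-1,5,6-trimethyl-1,2,3,5,6,7,8,8a-octahydronaphthalene-1-carboxylate | COC(=O)[C@@]1(C)CCC=C2[C@H]1CC[C@@H](C)[C@]2(C)CC/C(C)=C/CO | intermediate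
18 | methyl (1S,5S,6R,8aR)-5-[(3E)-5-acetoxy-3-methylpent-3-en-1-yl]-1,5,6-trimethyl-1,2,3,5,6,7,8,8a-octahydronaphthalene-1-carboxylate | COC(=O)[C@@]1(C)CCC=C2[C@H]1CC[C@@H](C)[C@]2(C)CC/C(C)=C/COC(C)=O | target

**Step count**

Total steps: 11. Longest linear sequence: 10 steps (steps 1 and 3–11, from compound 1); step 2 is a one-step side branch.

**Steps most likely to fail**

Step 9. The macrocyclizing cycloaddition may be too slow, so that oligomerization, Lewis-acid ionization of the allylic ester or cationic decomposition of the diene takes over; bonding of C4 to C2 instead of C5 is also possible. The fallback drops the tether. It sets out from 14 and returns at 18. Alcohol 14 is acetylated (Ac2O, pyridine, DMAP) to the dienyl acetate F1. F1 is then heated in neat methyl methacrylate (BHT, sealed tube, about 140 °C, or under 10–12 kbar at rt) in an intermolecular Diels–Alder reaction that should give 18 directly. The "ortho" orientation is expected from the 1-vinylcyclohexene substitution pattern and the face from the pseudoaxial C9 methyl group. The endo/exo ratio at C4 is unguided, so 18 would have to be separated from its isomers by chromatography.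

Step 3. The hindered tetrasubstituted enolate may be O-alkylated, or may act as a base and eliminate the triflate, instead of forming the C9–C11 bond. The fallback builds the side chain by conjugate addition and olefination. It sets out from 3 and returns at 14. A Mukaiyama–Michael addition of 3 to methyl vinyl ketone (BF3·OEt2, CH2Cl2, −78 °C), again anti to the C8 methyl, should give diketone F2. Horner–Wadsworth–Emmons olefination of the unhindered methyl ketone (triethyl phosphonoacetate, NaH, THF) gives the (E)-enoate F3 after removal of the Z isomer. KHMDS/PhNTf2 converts the ring ketone to enol triflate F4, Stille vinylation gives dienyl ester F5, and DIBAL-H (CH2Cl2, −78 °C) reduces the ester to 14.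

Step 10. Attack of methoxide at the carbonyl next to the quaternary C4 may be sluggish and reversible, leaving lactone or allowing slow cleavage at the allylic C15–O bond. The fallback forms the methyl ester by carboxylate alkylation instead of acyl substitution. It sets out from 16 and returns at 17. Irreversible saponification (KOH, aqueous dioxane, reflux; acidify) gives hydroxy acid F6, and MeI/K2CO3 in DMF methylates the carboxylate selectively to give 17.

**Further compounds**

F1 | step 9 | (2E)-5-[(1S,6R)-2-ethenyl-1,6-dimethylcyclohex-2-en-1-yl]-3-methylpent-2-en-1-yl acetate | C=CC1=CCC[C@@H](C)[C@]1(C)CC/C(C)=C/COC(C)=O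
F2 | step 3 | (2S,3R)-2,3-dimethyl-2-(3-oxobutyl)cyclohexan-1-one | O=C1CCC[C@@H](C)[C@]1(C)CCC(C)=O
F3 | step 3 | ethyl (2E)-5-[(1S,2R)-1,2-dimethyl-6-oxocyclohexyl]-3-methylpent-2-enoate | O=C1CCC[C@@H](C)[C@]1(C)CC/C(C)=C/C(=O)OCC
F4 | step 3 | ethyl (2E)-5-[(1S,6R)-1,6-dimethyl-2-{[(trifluoromethyl)sulfonyl]oxy}cyclohex-2-en-1-yl]-3-methylpent-2-enoate | FC(F)(F)S(=O)(=O)OC1=CCC[C@@H](C)[C@]1(C)CC/C(C)=C/C(=O)OCC
F5 | step 3 | ethyl (2E)-5-[(1S,6R)-2-ethenyl-1,6-dimethylcyclohex-2-en-1-yl]-3-methylpent-2-enoate | C=CC1=CCC[C@@H](C)[C@]1(C)CC/C(C)=C/C(=O)OCC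
F6 | step 10 | (1S,5S,6R,8aR)-5-[(3E)-5-hydroxy-3-methylpent-3-en-1-yl]-1,5,6-trimethyl-1,2,3,5,6,7,8,8a-octahydronaphthalene-1-carboxylic acid | OC(=O)[C@@]1(C)CCC=C2[C@H]1CC[C@@H](C)[C@]2(C)CC/C(C)=C/CO
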